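(The readings are simulated for substances that don't exist; scatter was added.)

5 questions hang on one ratio: the share of target among target, cross product and isomer of the product, in 4 flasks set at different temperatures.

| flask | starting material | reagent | second substrate | temperature | remark | time |
|---|---|---|---|---|---|---|
| Friday's | 0.034 M | 0.055 M (fed, over 40 min) | 0.050 M | 22 °C | run made earlier; the fed solution adds 0.20 times the starting volume |  |
| Sunday's | 0.075 M | 0.055 M (fed, over 40 min) | 0.050 M | 72 °C | run made earlier; the fed solution adds 0.20 times the starting volume |  |
| north | 0.050 M | 0.0550 M (fed, over 40 min) | 0.0500 M | 30 °C | the fed solution adds 0.20 times the starting volume | 2.5 h |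
| north-west | 0.050 M | 0.0550 M (fed, over 40 min) | 0.0500 M | 60 °C | the fed solution adds 0.20 times the starting volume | 2.5 h |
| west | 0.050 M | 0.0550 M (fed, over 40 min) | 0.0500 M | 0 °C | the fed solution adds 0.20 times the starting volume | 2.5 h |
| south | 0.050 M | 0.0550 M (fed, over 40 min) | 0.0500 M | 90 °C | the fed solution adds 0.20 times the starting volume | 2.5 h |

- Friday's (time / min: target / %, cross product / %, isomer of the product / %): 10.0: 5.9, 5.1, 0.8; 20.0: 10.5, 9.8, 6.2; 30.0: 13.2, 11.9, 13.8; 60.0: 11.8, 15.8, 34.6; 120: 5.7, 17.4, 47.1
- Sunday's (time / min: target / %, cross product / %, isomer of the product / %): 1.33: 0, 23.1, 0; 4.00: 0, 45.1, 3.4; 8.00: 1.9, 54.1, 8.0; 10.0: 1.5, 55.5, 14.1; 15.0: 0.9, 58.5, 19.2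

(readings scatter by 1 percentage point)

1. the flask that comes out highest in share of target in all that became target or cross product or isomer of the product, or "all alike" when all lie within 1.5 percentage points (north / north-west / west / south / all alike)
2. share of target in all that became target or cross product or isomer of the product, north
3. share of target in all that became target or cross product or isomer of the product, north-west
4. share of target in all that became target or cross product or isomer of the product, west
5. share of target in all that became target or cross product or isomer of the product, south

- charges are per starting volume, the dose included; the dosed solution carries all of it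
- steps under discussion: starting material + reagent <-> target; second substrate + reagent -> second product; starting material + second substrate -> cross product; target <-> isomer of the product

The share can be built up one process at a time. With the main step alone, starting material + reagent to target, it stands at 100 %.

Isomerisation comes next, with d c(isomer)/dt = k c(target). Replacing the curve of c(target) by its mean over an interval gives k as the isomer gained, divided by the mean target and by the interval: the mean-target constant. Friday's readings from 30.0 min to 60.0 min give 0.0555 /min. Sunday's readings from 8.00 min to 15.0 min give 1.14 /min, but target there falls to 0.9 % against a scatter of 1 percentage point and the way back is running, so this is read as a lower limit. The factor between the two readings is 20.6. Dividing Friday's constant by its square root, for the step down from 22 °C to 0 °C, gives 0.0122 /min for west, an upper estimate.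

Target made steadily over 2.5 h has a mean age of half that time, so west's isomer count is 0.916. The mean curve then gives target over target plus isomer as 1/(1 + count). The exact integral for steady production comes out lower, by 6.3 points, and that is the error of the mean.

Cross product comes last. Friday's final reading puts it at 0.330 of target plus isomer, and that ratio is carried over to west.

| Processes counted | Share of target, west |
|---|---|
| main step | 100 % |
| plus isomerisation, mean curve | 52.2 % |
| plus isomerisation, exact integral | 45.8 % |
| plus cross product | 34.5 % |

Friday's constant over 2.5 h already counts 8.32, so north, north-west and south, at 30 °C and up, are put below 10.8 %, Friday's last target over target plus isomer. West should therefore lead, at 34.5 % or above.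

The forecast also names west, with 33 % there and 5.5 %, 2 % and 0.4 % for north, north-west and south: “Only at 0 °C is isomerisation slow”.

The flasks give west as highest, with west at 65.5 %, above the reckoned 34.5 %, and north, north-west and south at 2.79 %, 1.76 % and 0.753 %.

    starting material + reagent ⇌ target (K = 40.0 /M, k = 11.0 /M/h, Ea = 65.0 kJ/mol, ΔH = 24.0 kJ/mol)
    second substrate + reagent → second product (k = 16.0 /M/h, Ea = 60.0 kJ/mol)
    starting material + second substrate → cross product (k = 0.970 /M/h, Ea = 63.0 kJ/mol)
    target ⇌ isomer of the product (K = 19.0, k = 0.160 /h, Ea = 94.0 kJ/mol, ΔH = 2.00 kJ/mol)
    (constants at 0 °C)

West's own states give the mean-target constant again: from 0.667 h to 2.50 h it is 0.00320 /min, which counts 0.480 over 2.5 h: kinetic control. North, counted at 8.32 with Friday's constant, is under thermodynamic control, with isomer over target at 21.9 after 2.50 h and 20.7 after 25.0 h. Left for 25.0 h, west counts 4.80, and the time allowed is the main reason that its share stands at 65.5 % after 2.5 h and falls to 4.59 % at the tenfold time.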